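**Remark on the chemistry (assumption):** the cycloaddition partner is used with C3–C4 saturated. An O-silyl dienolate that already held the C3=C4 bond (a 2-siloxy-6H-pyran) is expected to open at O1–C2 by β-elimination or oxa-6π cycloreversion to a (2Z,4)-dienoate and so lose the stereocentre. The double bond is therefore introduced in the step after the ring construction. Atom numbers are those of the chromene (O1, C2, C3, C4, C4a, C5–C8, C8a); pyrone atoms are called "pyrone C3" and so on.

## Analysis of the target

The target is a 2H-chromene (O1, C2, C3=C4, C4a–C8a) with an acetyl group at C6 and a hydroxyl at C7 that is hydrogen-bonded to the acetyl oxygen. C2 carries a methyl group and a CH2O group esterified with (E)-4-hydroxy-3-methoxycinnamic acid. There is one stereocentre, C2, of R configuration; it is fully substituted (O1, C3, CH3, CH2O), so only the absolute configuration has to be controlled. The sensitive elements are these: the O1–C2 bond is tertiary, allylic and phenolic and can ionise under protic or Lewis acids, which would scramble C2; the C3=C4 bond is styrene-like; the cinnamate is labile to base and nucleophiles; and there are two free phenols. The synthesis is hard for two reasons: CH3 and CH2O at C2 are similar in size, so setting this centre by catalysis is unreliable, and the arene is 1,2,4,5-tetrasubstituted with the acetyl group para to O1. The plan rests on a match of patterns: C5, C6, C7 and C8 carry H, acyl, oxygen and H, as do C6, C5, C4 and C3 of a 4-alkoxy-2-pyrone-5-carboxylate. At the same time C4a=C8a–O1, with C2 attached to O1, is the enol-ether side of a six-membered lactone whose C6 is the stereocentre. The benzene ring can therefore be built onto a pyran ring that already holds C2.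

## Retrosynthetic reasoning

The last bond cut is the ester C–O bond between the C2 hydroxymethyl group and the cinnamoyl carbon. This gives alcohol 17 and the phenol-protected acid 20, which comes from 18 in one operation. The 7-hydroxyl stays as its methyl ether until after the acylation (21 → 22 → 23), so 17 offers a single hydroxyl and no choice between an alcohol and a phenol arises. Forward, this needs a carbodiimide esterification of a neopentyl-type primary alcohol, then chelation-directed O-demethylation next to the acetyl group, then removal of the aryl silyl ether.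

The acetyl group of 17 is traced through 16 and acid 15 to the methyl ester of 14 (addition of a methyl organometallic to the carboxylate). The ester is kept this long because it is the electron-withdrawing group the ring construction needs. The forward steps only change the C6 substituent and unmask the primary alcohol.

The C3=C4 double bond of 14 is removed next, giving chroman 13. A cycloaddition partner with C3=C4 in place would have O1–C2 allylic to its enolate terminus and could open by β-elimination, erasing C2; it could also react through its γ-carbon or as a diene. With C3 and C4 saturated the partner is an ordinary lactone enolate derivative. Forward, C4 of 13 is benzylic, ortho to O1 and para to the 7-methoxy group, and C2 has no hydrogen, so hydride abstraction by a quinone followed by loss of a C3 proton can only give the C3=C4 alkene.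

The key disconnection cuts C8a–C8 and C4a–C5 of 13. It takes the benzene ring apart and leaves the pyran ring with its stereocentre, giving ketene silyl acetal 6 (C4a=C8a, with O1 and a silyloxy group on C8a) and pyrone 10, whose C3, C4, C5 and C6 become C8, C7, C6 and C5. Cutting here means no bond to C2 is made or broken after the chiral starting material, and the arene arrives with ester and methoxy group already adjacent. The forward reaction must deliver the regiochemistry (nucleophilic C4a to pyrone C6), decarboxylative cycloreversion of the bridged lactone, and loss of the silyloxy group, not of O1, on aromatisation.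

Compound 6 is the O-silylated enolate of lactone 5. The lactone C–O bond is cut to 1,5-diol 4 (oxidative lactonisation forward), and the primary hydroxyl of 4 is traced to the terminal alkene of 3 (anti-Markovnikov hydration). The C3–C4 bond of 3 is cut between an allyl nucleophile and the CH2 terminus of epoxide 2, the silyl ether of commercial 1. The epoxide is opened at its unsubstituted carbon, so the quaternary carbon keeps all four bonds and its configuration.

Pyrone 10 is the methyl ether of hydroxypyrone 9. This is disconnected at O1–C6 and C5–C6 (pyrone numbering) to 7 and a one-carbon unit at the formate oxidation level, with enol ether 8 on the way.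

## Alternatives that were turned down

Alternative 1: The pyran ring is traced back to a five-membered ring by removing C4, so C3–C4 and C4–C4a are the bonds made. The precursor is (S)-5-bromo-2-[(tert-butyldiphenylsilyloxy)methyl]-6-(methoxymethoxy)-2-methylbenzofuran-3(2H)-one A2, in which C2 is already the quaternary stereocentre. Forward, a silyl-substituted diazomethane adds to the Lewis-acid-activated ketone and the aryl carbon migrates with loss of dinitrogen, giving (S)-6-bromo-2-[(tert-butyldiphenylsilyloxy)methyl]-7-(methoxymethoxy)-2-methylchroman-3-one A1.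
- For it: the arene is used with all substituents in place (bromine as latent acetyl), so the benzene substitution pattern is never at risk, and homologation of aryl ketones by diazoalkanes is an established reaction type. On both points it is stronger than the chosen route.
- Against it: the ketone of A2 is a vinylogous ester next to a fully substituted carbon, so addition is slow and epoxide formation, double homologation and migration of C2 compete. A2 itself needs an enantioselective construction of an α-quaternary α-aryloxy ketone, with no evident chiral-pool entry. A1 is at the wrong oxidation pattern: reduction and dehydration (for C3=C4), bromine-to-acetyl exchange, acidic removal of the methoxymethyl group on an acid-labile chromene, desilylation and acylation follow, roughly seven further steps.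
- Comparison: the chosen route offers instead a stereocentre taken unchanged from a commercial epoxide and a ring-construction product with ester and methoxy group already at the right positions.

Alternative 2: Only C4–C4a is cut. The precursor is the tertiary aryl propargyl ether (R)-2-[4-acetyl-3-(triisopropylsilyloxy)phenoxy]-2-methylbut-3-yn-1-yl acetate A4. Forward, a cationic gold catalyst activates the terminal alkyne, and the arene carbon para to the silyloxy group attacks the alkyne terminus in a 6-endo-dig closure, giving (R)-[6-acetyl-2-methyl-7-(triisopropylsilyloxy)-2H-chromen-2-yl]methyl acetate A3.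
- For it: it is the shortest plan. The arene half is an inexpensive phenol, C3=C4 and the acetyl group are in place after the key step, and no dehydrogenation or demethylation is needed. In step economy it is clearly stronger than the chosen route.
- Against it: the stereocentre of A4, a tertiary propargylic aryl ether carbon bearing CH3 and CH2OAc, must first be made enantiopure. Ether formation at such a carbon runs through ionisable intermediates, and a desymmetrising or enzymatic step tells CH3 from CH2OAc poorly at a quaternary centre. Under gold the same C–O bond can ionise, so the configuration is at risk in the key step itself. The acetyl-deactivated arene is a weak nucleophile; 5-exo closure, attack at the carbon between the two oxygens, and participation of the neighbouring acetate compete.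
- Comparison: the chosen route gives up brevity, but C2 comes from the chiral pool through steps that never touch its bonds, and the arene pattern is fixed by the polarity of the cycloaddition.

Alternative 3: The pyran ring is cut at O1–C2 and C3–C4. 5-Acetyl-2,4-dihydroxybenzaldehyde A6 and (E)-4-[(tert-butyldimethylsilyl)oxy]-3-methylbut-2-enal A7 are combined under a chiral secondary amine of the diarylprolinol silyl ether type. Iminium activation, oxa-Michael addition of the ortho hydroxyl to the β-carbon, enamine aldol onto the formyl group and dehydration give (R)-6-acetyl-2-[(tert-butyldimethylsilyloxy)methyl]-7-hydroxy-2-methyl-2H-chromene-3-carbaldehyde A5.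
- For it: one catalytic step makes both ring bonds and the stereocentre from two achiral pieces, and C3=C4 and the complete arene are present afterwards. As a catalytic asymmetric entry it is more elegant than a chiral-pool route.
- Against it: the domino is well behaved for β-monosubstituted enals. With the β,β-disubstituted A7 the oxa-Michael step must build a fully substituted carbon against a reversible, unfavourable equilibrium, the iminium geometry is poorly controlled, and the catalyst must distinguish CH3 from CH2OSi. Enantiocontrol is thus weakest at the one atom that matters. A5 also carries a formyl group at C3 that the target lacks, so a decarbonylation (typically with a stoichiometric rhodium complex) must follow on a substrate with a free phenol and a ketone. Retro-oxa-Michael opening of A5 can erode its purity.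
- Comparison: the chosen route is longer to the bicyclic core but leaves no doubt about the configuration and adds no carbon that must be excised.

Key step: step 8

## Route

Step 1
Reactants: 1 (S)-2-methylglycidol, [(2S)-2-methyloxiran-2-yl]methanol
Product: 2 tert-butyldimethyl{[(2R)-2-methyloxiran-2-yl]methoxy}silane
Conditions: TBSCl, imidazole, CH2Cl2, 0 °C → rt
Reagents that add atoms: tert-butyldimethylsilyl chloride, CC(C)(C)[Si](C)(C)Cl
Why: Standard silylation of a primary alcohol; no bond to the stereocentre is touched, and the descriptor changes from S to R only because CH2OSi now outranks the ring CH2.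

Step 2
Reactants: 2 tert-butyldimethyl{[(2R)-2-methyloxiran-2-yl]methoxy}silane
Product: 3 (2R)-1-[(tert-butyldimethylsilyl)oxy]-2-methylhex-5-en-2-ol
Conditions: allylMgCl, CuI (10 mol %), THF, −30 → 0 °C; aq. NH4Cl
Reagents that add atoms: allylmagnesium chloride, C=CC[Mg]Cl
Why: Copper-catalysed Grignard opening of a 2,2-disubstituted epoxide takes place at the unsubstituted CH2 (SN2), so the quaternary carbon keeps its configuration; the new C–C bond is the future C3–C4 bond.

Step 3
Reactants: 3 (2R)-1-[(tert-butyldimethylsilyl)oxy]-2-methylhex-5-en-2-ol
Product: 4 (5R)-6-[(tert-butyldimethylsilyl)oxy]-5-methylhexane-1,5-diol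
Conditions: 9-BBN (2.2 equiv), THF, 0 °C → rt; then NaOH, H2O2, 0 °C → rt
Reagents that add atoms: hydrogen peroxide, OO
Why: Hydroboration–oxidation with a bulky dialkylborane places the hydroxyl on the terminal carbon of the monosubstituted alkene; excess borane covers the free tertiary hydroxyl, and the silyl ether is stable to alkaline peroxide.

Step 4
Reactants: 4 (5R)-6-[(tert-butyldimethylsilyl)oxy]-5-methylhexane-1,5-diol
Product: 5 (6R)-6-{[(tert-butyldimethylsilyl)oxy]methyl}-6-methyloxan-2-one
Conditions: TEMPO (20 mol %), PhI(OAc)2 (2.5 equiv), CH2Cl2, rt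
Reagents that add atoms: none
Why: Oxoammonium (TEMPO) oxidation converts only the primary alcohol into the aldehyde, which closes to the six-membered lactol with the tertiary hydroxyl and is oxidised further to the lactone (oxidative lactonisation of a 1,5-diol).

Step 5
Reactants: 5 (6R)-6-{[(tert-butyldimethylsilyl)oxy]methyl}-6-methyloxan-2-one
Product: 6 tert-butyl{[(2R)-2-{[(tert-butyldimethylsilyl)oxy]methyl}-2-methyl-3,4-dihydro-2H-pyran-6-yl]oxy}dimethylsilane
Conditions: LiN(iPr)2, THF, −78 °C; TBSCl, DMPU, −78 °C → rt; pentane, filtration, no aqueous work-up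
Reagents that add atoms: tert-butyldimethylsilyl chloride, CC(C)(C)[Si](C)(C)Cl
Why: Kinetic enolisation of the δ-lactone at its only acidic position and O-silylation in the presence of a polar cosolvent should give the cyclic ketene silyl acetal (silyl ketene acetal formation), which is used without contact with water.

Step 6
Reactants: 7 dimethyl 3-oxopentanedioate
Product: 9 methyl 4-hydroxy-2-oxo-2H-pyran-5-carboxylate, via ethoxymethylene diester 8 (not isolated)
Conditions: HC(OEt)3, Ac2O, 130 °C; concentrate; then aq. HCl, rt
Reagents that add atoms: triethyl orthoformate, CCOC(OCC)OCC; water, O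
Why: Orthoformate condensation at one of the two equivalent active methylene groups gives enol ether 8; acid hydrolysis to the hydroxymethylene compound and attack of its enol oxygen on the distal ester close the 2-pyrone ring (condensation and lactonisation).

Step 7
Reactants: 9 methyl 4-hydroxy-2-oxo-2H-pyran-5-carboxylate
Product: 10 methyl 4-methoxy-2-oxo-2H-pyran-5-carboxylate
Conditions: Me2SO4, K2CO3, acetone, reflux
Reagents that add atoms: dimethyl sulfate, COS(=O)(=O)OC
Why: 4-Hydroxy-2-pyrones are vinylogous acids and are alkylated on the 4-oxygen by a hard methylating agent under carbonate conditions (O-methylation), which fixes the 2-pyrone tautomer needed as the diene.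

Step 8
Reactants: 6 tert-butyl{[(2R)-2-{[(tert-butyldimethylsilyl)oxy]methyl}-2-methyl-3,4-dihydro-2H-pyran-6-yl]oxy}dimethylsilane; 10 methyl 4-methoxy-2-oxo-2H-pyran-5-carboxylate
Product: 13 methyl (2R)-2-{[(tert-butyldimethylsilyl)oxy]methyl}-7-methoxy-2-methyl-3,4-dihydro-2H-chromene-6-carboxylate, via bridged lactone cycloadduct 11 (not isolated), via siloxy dihydroarene 12 (not isolated)
Conditions: 6 (1.5 equiv), PhMe, 110 °C, sealed tube; then DBU, 60 °C
Reagents that add atoms: none
Why: Proposed new method: the electron-rich ketene silyl acetal 6 should add to the electron-poor diene of 10 in an inverse-electron-demand Diels–Alder reaction, probably asynchronously: its nucleophilic β-carbon (future C4a) bonds to pyrone C6, the position β to the ester and δ to the lactone carbonyl, and its acetal carbon (future C8a) bonds to pyrone C3, the enolate terminus of the developing zwitterion, which the 4-methoxy group makes more nucleophilic. Bridged lactone 11 should lose CO2 by retro-[4+2] at the reaction temperature to give dihydroarene 12, and loss of silanol across C8a–C4a aromatises it; C4a–H is γ to the ester, so DBU can take this through an E1cB path. The closest known reaction type is the cycloaddition of coumalate and other 2-pyrone esters with ketene acetals and enol ethers, which gives benzoates after loss of CO2 and an alcohol; a lactone-derived ketene silyl acetal has not been paired with a 4-alkoxy-2-pyrone-5-carboxylate to give a chroman. The benzene ring is the one ring closed: it is formed by an intermolecular [4+2] cycloaddition that makes C8a–C8 and C4a–C5 and is annulated onto the existing dihydropyran. The stereocentres that appear at C4a, C5, C8 and C8a are all erased on aromatisation, so none needs control, and C2 lies outside the reacting atoms and is carried through unchanged. The step needs regioselectivity (ester para to O1, methoxy meta), which the polarity match above secures, and it needs the silyloxy group, not O1, to leave from C8a: silanolate is the better nucleofuge and its departure keeps the aryl ether, while acid, which would protonate O1 preferentially, is excluded.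

Step 9
Reactants: 13 methyl (2R)-2-{[(tert-butyldimethylsilyl)oxy]methyl}-7-methoxy-2-methyl-3,4-dihydro-2H-chromene-6-carboxylate
Product: 14 methyl (2R)-2-{[(tert-butyldimethylsilyl)oxy]methyl}-7-methoxy-2-methyl-2H-chromene-6-carboxylate
Conditions: DDQ (1.5 equiv), 1,4-dioxane (dry), 100 °C
Reagents that add atoms: none
Why: Quinone dehydrogenation of a chroman: hydride abstraction at benzylic C4 is assisted by O1 (ortho) and the 7-methoxy group (para), and the only proton that can then be lost is on C3, since C2 is quaternary; the silyl ether and the ester are inert to DDQ under anhydrous conditions.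

Step 10
Reactants: 14 methyl (2R)-2-{[(tert-butyldimethylsilyl)oxy]methyl}-7-methoxy-2-methyl-2H-chromene-6-carboxylate
Product: 15 (2R)-2-{[(tert-butyldimethylsilyl)oxy]methyl}-7-methoxy-2-methyl-2H-chromene-6-carboxylic acid
Conditions: LiOH, THF/MeOH/H2O, 50 °C; then dilute HCl to pH 4, 0 °C
Reagents that add atoms: lithium hydroxide, [Li+].[OH-]
Why: Saponification of the aryl ester; the primary silyl ether and the chromene are stable to aqueous hydroxide, and acidification is kept mild and cold to protect both.

Step 11
Reactants: 15 (2R)-2-{[(tert-butyldimethylsilyl)oxy]methyl}-7-methoxy-2-methyl-2H-chromene-6-carboxylic acid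
Product: 16 1-[(2R)-2-{[(tert-butyldimethylsilyl)oxy]methyl}-7-methoxy-2-methyl-2H-chromen-6-yl]ethan-1-one
Conditions: MeLi (3.5 equiv), THF, 0 °C → rt; inverse quench into cold H2O
Reagents that add atoms: methyllithium, [Li]C
Why: Addition of methyllithium to the lithium carboxylate gives a dilithio gem-diolate that does not collapse before hydrolysis, so the methyl ketone results (organolithium–carboxylate ketone synthesis); nothing else in 15 is electrophilic.

Step 12
Reactants: 16 1-[(2R)-2-{[(tert-butyldimethylsilyl)oxy]methyl}-7-methoxy-2-methyl-2H-chromen-6-yl]ethan-1-one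
Product: 17 1-[(2R)-2-(hydroxymethyl)-7-methoxy-2-methyl-2H-chromen-6-yl]ethan-1-one
Conditions: Bu4NF, THF, 0 °C → rt
Reagents that add atoms: none
Why: Fluoride cleaves the primary silyl ether (desilylation); the ketone, the aryl methyl ether and the chromene are inert.

Step 13
Reactants: 18 ferulic acid, (E)-3-(4-hydroxy-3-methoxyphenyl)prop-2-enoic acid
Product: 20 (E)-3-{4-[(tert-butyldimethylsilyl)oxy]-3-methoxyphenyl}prop-2-enoic acid, via silyl ester 19 (not isolated)
Conditions: TBSCl (2.3 equiv), imidazole, DMF, rt; then K2CO3 (cat.), THF/MeOH/H2O, 0 °C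
Reagents that add atoms: tert-butyldimethylsilyl chloride, CC(C)(C)[Si](C)(C)Cl
Why: Both the phenol and the acid are silylated, and the far more labile silyl ester is then hydrolysed selectively, leaving the aryl silyl ether (phenol protection).

Step 14
Reactants: 17 1-[(2R)-2-(hydroxymethyl)-7-methoxy-2-methyl-2H-chromen-6-yl]ethan-1-one; 20 (E)-3-{4-[(tert-butyldimethylsilyl)oxy]-3-methoxyphenyl}prop-2-enoic acid
Product: 21 [(2R)-6-acetyl-7-methoxy-2-methyl-2H-chromen-2-yl]methyl (E)-3-{4-[(tert-butyldimethylsilyl)oxy]-3-methoxyphenyl}prop-2-enoate
Conditions: EDC·HCl, DMAP, CH2Cl2, 0 °C → rt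
Reagents that add atoms: none
Why: Steglich esterification; 17 has a single hydroxyl, so no chemoselectivity question arises, the aryl silyl ether prevents self-condensation of the acid, and the (E)-alkene is not touched.

Step 15
Reactants: 21 [(2R)-6-acetyl-7-methoxy-2-methyl-2H-chromen-2-yl]methyl (E)-3-{4-[(tert-butyldimethylsilyl)oxy]-3-methoxyphenyl}prop-2-enoate
Product: 22 [(2R)-6-acetyl-7-hydroxy-2-methyl-2H-chromen-2-yl]methyl (E)-3-{4-[(tert-butyldimethylsilyl)oxy]-3-methoxyphenyl}prop-2-enoate
Conditions: BCl3 (1.5 equiv), CH2Cl2, −78 °C; aq. NaHCO3
Reagents that add atoms: none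
Why: BCl3 binds between the acetyl oxygen and the 7-methoxy oxygen and chloride removes the methyl group (chelation-directed demethylation of an ortho-acyl aryl methyl ether); the non-chelated methoxy group of the cinnamate and the ester should not be cleaved at −78 °C, and loss of the aryl silyl ether, should it occur, only anticipates step 16.

Step 16
Reactants: 22 [(2R)-6-acetyl-7-hydroxy-2-methyl-2H-chromen-2-yl]methyl (E)-3-{4-[(tert-butyldimethylsilyl)oxy]-3-methoxyphenyl}prop-2-enoate
Product: 23 [(2R)-6-acetyl-7-hydroxy-2-methyl-2H-chromen-2-yl]methyl (E)-3-(4-hydroxy-3-methoxyphenyl)prop-2-enoate (CNP0375196.1)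
Conditions: Bu4NF, AcOH, THF, 0 °C
Reagents that add atoms: none
Why: Buffered fluoride removes the aryl silyl ether without touching the cinnamate or the chromene (desilylation), giving 23 with C2 unchanged since step 1.

## Compound list

1 | (S)-2-methylglycidol, [(2S)-2-methyloxiran-2-yl]methanol | OC[C@@]1(C)CO1 | starting material
2 | tert-butyldimethyl{[(2R)-2-methyloxiran-2-yl]methoxy}silane | CC(C)(C)[Si](C)(C)OC[C@@]1(C)CO1 | intermediate
3 | (2R)-1-[(tert-butyldimethylsilyl)oxy]-2-methylhex-5-en-2-ol | CC(C)(C)[Si](C)(C)OC[C@@](O)(C)CCC=C | intermediate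
4 | (5R)-6-[(tert-butyldimethylsilyl)oxy]-5-methylhexane-1,5-diol | CC(C)(C)[Si](C)(C)OC[C@@](O)(C)CCCCO | intermediate
5 | (6R)-6-{[(tert-butyldimethylsilyl)oxy]methyl}-6-methyloxan-2-one | CC(C)(C)[Si](C)(C)OC[C@@]1(C)CCCC(=O)O1 | intermediate
6 | tert-butyl{[(2R)-2-{[(tert-butyldimethylsilyl)oxy]methyl}-2-methyl-3,4-dihydro-2H-pyran-6-yl]oxy}dimethylsilane | CC(C)(C)[Si](C)(C)OC[C@@]1(C)CCC=C(O[Si](C)(C)C(C)(C)C)O1 | intermediate
7 | dimethyl 3-oxopentanedioate | COC(=O)CC(=O)CC(=O)OC | starting material
8 | dimethyl 2-(ethoxymethylidene)-3-oxopentanedioate (alkene geometry not defined; not isolated) | CCOC=C(C(=O)OC)C(=O)CC(=O)OC | intermediate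
9 | methyl 4-hydroxy-2-oxo-2H-pyran-5-carboxylate | COC(=O)C1=COC(=O)C=C1O | intermediate
10 | methyl 4-methoxy-2-oxo-2H-pyran-5-carboxylate | COC(=O)C1=COC(=O)C=C1OC | intermediate
11 | bridged lactone cycloadduct, methyl (2R)-8a-[(tert-butyldimethylsilyl)oxy]-2-{[(tert-butyldimethylsilyl)oxy]methyl}-7-methoxy-2-methyl-10-oxo-3,4,4a,5,8,8a-hexahydro-2H-5,8-(epoxymethano)chromene-6-carboxylate (bridge O on C5, bridge C=O on C8; centres at C4a, C5, C8, C8a unassigned and erased later; not isolated) | O=C1OC2C(C(=O)OC)=C(OC)C1C3(O[Si](C)(C)C(C)(C)C)O[C@@](C)(CO[Si](C)(C)C(C)(C)C)CCC23 | intermediate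
12 | methyl (2R)-8a-[(tert-butyldimethylsilyl)oxy]-2-{[(tert-butyldimethylsilyl)oxy]methyl}-7-methoxy-2-methyl-3,4,4a,8a-tetrahydro-2H-chromene-6-carboxylate (centres at C4a and C8a unassigned and erased later; not isolated) | COC(=O)C1=CC2CC[C@](C)(CO[Si](C)(C)C(C)(C)C)OC2(O[Si](C)(C)C(C)(C)C)C=C1OC | intermediate
13 | methyl (2R)-2-{[(tert-butyldimethylsilyl)oxy]methyl}-7-methoxy-2-methyl-3,4-dihydro-2H-chromene-6-carboxylate | COC(=O)c1cc2CC[C@](C)(CO[Si](C)(C)C(C)(C)C)Oc2cc1OC | intermediate
14 | methyl (2R)-2-{[(tert-butyldimethylsilyl)oxy]methyl}-7-methoxy-2-methyl-2H-chromene-6-carboxylate | COC(=O)c1cc2C=C[C@](C)(CO[Si](C)(C)C(C)(C)C)Oc2cc1OC | intermediate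
15 | (2R)-2-{[(tert-butyldimethylsilyl)oxy]methyl}-7-methoxy-2-methyl-2H-chromene-6-carboxylic acid | OC(=O)c1cc2C=C[C@](C)(CO[Si](C)(C)C(C)(C)C)Oc2cc1OC | intermediate
16 | 1-[(2R)-2-{[(tert-butyldimethylsilyl)oxy]methyl}-7-methoxy-2-methyl-2H-chromen-6-yl]ethan-1-one | CC(=O)c1cc2C=C[C@](C)(CO[Si](C)(C)C(C)(C)C)Oc2cc1OC | intermediate
17 | 1-[(2R)-2-(hydroxymethyl)-7-methoxy-2-methyl-2H-chromen-6-yl]ethan-1-one | CC(=O)c1cc2C=C[C@](C)(CO)Oc2cc1OC | intermediate
18 | ferulic acid, (E)-3-(4-hydroxy-3-methoxyphenyl)prop-2-enoic acid | COc1cc(/C=C/C(=O)O)ccc1O | starting material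
19 | tert-butyldimethylsilyl (E)-3-{4-[(tert-butyldimethylsilyl)oxy]-3-methoxyphenyl}prop-2-enoate (not isolated) | COc1cc(/C=C/C(=O)O[Si](C)(C)C(C)(C)C)ccc1O[Si](C)(C)C(C)(C)C | intermediate
20 | (E)-3-{4-[(tert-butyldimethylsilyl)oxy]-3-methoxyphenyl}prop-2-enoic acid | COc1cc(/C=C/C(=O)O)ccc1O[Si](C)(C)C(C)(C)C | intermediate
21 | [(2R)-6-acetyl-7-methoxy-2-methyl-2H-chromen-2-yl]methyl (E)-3-{4-[(tert-butyldimethylsilyl)oxy]-3-methoxyphenyl}prop-2-enoate | COc1cc(/C=C/C(=O)OC[C@@]2(C)C=Cc3cc(C(C)=O)c(OC)cc3O2)ccc1O[Si](C)(C)C(C)(C)C | intermediate
22 | [(2R)-6-acetyl-7-hydroxy-2-methyl-2H-chromen-2-yl]methyl (E)-3-{4-[(tert-butyldimethylsilyl)oxy]-3-methoxyphenyl}prop-2-enoate | COc1cc(/C=C/C(=O)OC[C@@]2(C)C=Cc3cc(C(C)=O)c(O)cc3O2)ccc1O[Si](C)(C)C(C)(C)C | intermediate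
23 | [(2R)-6-acetyl-7-hydroxy-2-methyl-2H-chromen-2-yl]methyl (E)-3-(4-hydroxy-3-methoxyphenyl)prop-2-enoate | COc1cc(/C=C/C(=O)OC[C@@]2(C)C=Cc3cc(C(C)=O)c(O)cc3O2)ccc1O | target

## Step count and least certain steps

Total: 16 steps. Longest linear sequence: 13 steps (steps 1–5, 8–12, 14–16); steps 6–7 and step 13 are side branches.

**Step 8 (key step, proposed new method).**
- What may go wrong: too little diene reactivity, because the 4-methoxy group raises the acceptor orbital of the pyrone, so that 6 is consumed by hydrolysis or silyl transfer first; conjugate addition at pyrone C6 without ring closure; and opening of the pyran ring by departure of O1 instead of the silyloxy group in the aromatising elimination.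
- Fallback (known reactions only, from 2, returning at 13): 2 would be treated with excess dimethylsulfonium methylide (Me3SI, n-BuLi, THF) to give the one-carbon-homologated tertiary allylic alcohol (R)-1-[(tert-butyldimethylsilyl)oxy]-2-methylbut-3-en-2-ol F1. Commercial methyl 4-bromo-2-methoxybenzoate would be iodinated para to the methoxy group (N-iodosuccinimide, CF3CO2H) to methyl 4-bromo-5-iodo-2-methoxybenzoate F2. Hydroboration of F1 with 9-BBN and B-alkyl Suzuki–Miyaura coupling at the C–I bond of F2 (PdCl2(dppf), K3PO4) would give methyl 4-bromo-5-[(3R)-4-{[tert-butyldimethylsilyl]oxy}-3-hydroxy-3-methylbutyl]-2-methoxybenzoate F3. Palladium-catalysed intramolecular C–O coupling of the tertiary alcohol with the aryl bromide (Pd(OAc)2, a bulky biaryl di-tert-butylphosphine, Cs2CO3, PhMe) would close the pyran ring to 13. The ring construction by cycloaddition is given up; everything from 13 onward stays.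

**Step 9.**
- What may go wrong: slow hydride abstraction because of the ester, and capture of the benzylic cation by adventitious water, leading to oxygenation at C4 instead of dehydrogenation.
- Fallback (from 13, returning at 14): radical bromination at C4 (N-bromosuccinimide, AIBN, PhCF3, reflux) would give methyl (2R)-4-bromo-2-{[(tert-butyldimethylsilyl)oxy]methyl}-7-methoxy-2-methyl-3,4-dihydro-2H-chromene-6-carboxylate F4 (both C4 epimers), and elimination with DBU would give 14.

**Step 15.**
- What may go wrong: Lewis-acid ionisation of the tertiary allylic O1–C2 bond, with ring opening and erosion of the configuration at C2, and cleavage of the second methoxy group if the temperature rises.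
- Fallback (from 16, returning at 22): the methyl ether would be removed earlier by a nucleophile instead of a Lewis acid. NaSEt in DMF at 100 °C (SN2 at the methyl group, accelerated by the ortho acetyl group) would give 1-[(2R)-2-{[(tert-butyldimethylsilyl)oxy]methyl}-7-hydroxy-2-methyl-2H-chromen-6-yl]ethan-1-one F5. Desilylation with Bu4NF would give 1-[(2R)-7-hydroxy-2-(hydroxymethyl)-2-methyl-2H-chromen-6-yl]ethan-1-one F6. Carbodiimide acylation of F6 with a limiting amount of 20 should take the primary hydroxyl, the hydrogen-bonded phenol being the poorer nucleophile, and give 22.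

**Step 14.**
- What may go wrong: slow acylation of the neopentyl-type alcohol, so that rearrangement of the activated acid to an N-acylurea takes over.
- Fallback (from 17, returning at 21): the cinnamate would be built on the alcohol. Acylation with the small and more reactive 2-(diethoxyphosphoryl)acetyl chloride (pyridine, CH2Cl2) would give [(2R)-6-acetyl-7-methoxy-2-methyl-2H-chromen-2-yl]methyl 2-(diethoxyphosphoryl)acetate F7. Horner–Wadsworth–Emmons olefination (LiCl, DBU, MeCN) with 4-[(tert-butyldimethylsilyl)oxy]-3-methoxybenzaldehyde F8, made from vanillin with TBSCl and imidazole, would give the (E)-ester 21.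

**Step 11.**
- What may go wrong: over-addition to the tertiary alcohol if the gem-diolate collapses before the quench, or incomplete addition to the poorly soluble carboxylate.
- Fallback (from 14, returning at 16, bypassing 15): direct conversion of the ester with MeNHOMe·HCl and iPrMgCl (THF, −20 °C) would give the Weinreb amide (2R)-2-{[(tert-butyldimethylsilyl)oxy]methyl}-N,7-dimethoxy-N,2-dimethyl-2H-chromene-6-carboxamide F9, and MeMgBr would give 16.

## Further compounds

F1 | step 8 | (R)-1-[(tert-butyldimethylsilyl)oxy]-2-methylbut-3-en-2-ol | CC(C)(C)[Si](C)(C)OC[C@@](O)(C)C=C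
F2 | step 8 | methyl 4-bromo-5-iodo-2-methoxybenzoate | COC(=O)c1cc(I)c(Br)cc1OC
F3 | step 8 | methyl 4-bromo-5-[(3R)-4-{[tert-butyldimethylsilyl]oxy}-3-hydroxy-3-methylbutyl]-2-methoxybenzoate | COC(=O)c1cc(CC[C@@](C)(O)CO[Si](C)(C)C(C)(C)C)c(Br)cc1OC
F4 | step 9 | methyl (2R)-4-bromo-2-{[(tert-butyldimethylsilyl)oxy]methyl}-7-methoxy-2-methyl-3,4-dihydro-2H-chromene-6-carboxylate (C4 epimers) | COC(=O)c1cc2C(Br)C[C@](C)(CO[Si](C)(C)C(C)(C)C)Oc2cc1OC
F5 | step 15 | 1-[(2R)-2-{[(tert-butyldimethylsilyl)oxy]methyl}-7-hydroxy-2-methyl-2H-chromen-6-yl]ethan-1-one | CC(=O)c1cc2C=C[C@](C)(CO[Si](C)(C)C(C)(C)C)Oc2cc1O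
F6 | step 15 | 1-[(2R)-7-hydroxy-2-(hydroxymethyl)-2-methyl-2H-chromen-6-yl]ethan-1-one | CC(=O)c1cc2C=C[C@](C)(CO)Oc2cc1O
F7 | step 14 | [(2R)-6-acetyl-7-methoxy-2-methyl-2H-chromen-2-yl]methyl 2-(diethoxyphosphoryl)acetate | CCOP(=O)(OCC)CC(=O)OC[C@@]1(C)C=Cc2cc(C(C)=O)c(OC)cc2O1
F8 | step 14 | 4-[(tert-butyldimethylsilyl)oxy]-3-methoxybenzaldehyde | COc1cc(C=O)ccc1O[Si](C)(C)C(C)(C)C
F9 | step 11 | (2R)-2-{[(tert-butyldimethylsilyl)oxy]methyl}-N,7-dimethoxy-N,2-dimethyl-2H-chromene-6-carboxamide | CON(C)C(=O)c1cc2C=C[C@](C)(CO[Si](C)(C)C(C)(C)C)Oc2cc1OC
A1 | alternative 1 | (S)-6-bromo-2-[(tert-butyldiphenylsilyloxy)methyl]-7-(methoxymethoxy)-2-methylchroman-3-one | C[C@@]1(CO[Si](c3ccccc3)(c4ccccc4)C(C)(C)C)Oc2cc(OCOC)c(Br)cc2CC1=O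
A2 | alternative 1 | (S)-5-bromo-2-[(tert-butyldiphenylsilyloxy)methyl]-6-(methoxymethoxy)-2-methylbenzofuran-3(2H)-one | C[C@@]1(CO[Si](c3ccccc3)(c4ccccc4)C(C)(C)C)Oc2cc(OCOC)c(Br)cc2C1=O
A3 | alternative 2 | (R)-[6-acetyl-2-methyl-7-(triisopropylsilyloxy)-2H-chromen-2-yl]methyl acetate | CC(=O)OC[C@@]1(C)C=Cc2cc(C(C)=O)c(O[Si](C(C)C)(C(C)C)C(C)C)cc2O1
A4 | alternative 2 | (R)-2-[4-acetyl-3-(triisopropylsilyloxy)phenoxy]-2-methylbut-3-yn-1-yl acetate | CC(=O)OC[C@@](C)(C#C)Oc1ccc(C(C)=O)c(O[Si](C(C)C)(C(C)C)C(C)C)c1
A5 | alternative 3 | (R)-6-acetyl-2-[(tert-butyldimethylsilyloxy)methyl]-7-hydroxy-2-methyl-2H-chromene-3-carbaldehyde | O=CC1=Cc2cc(C(C)=O)c(O)cc2O[C@@]1(C)CO[Si](C)(C)C(C)(C)C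
A6 | alternative 3 | 5-acetyl-2,4-dihydroxybenzaldehyde | O=Cc1cc(C(C)=O)c(O)cc1O
A7 | alternative 3 | (E)-4-[(tert-butyldimethylsilyl)oxy]-3-methylbut-2-enal | O=C/C=C(/CO[Si](C)(C)C(C)(C)C)C
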